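## Structural features

The target is a cis-fused decalin numbered as an eremophilane (ring A = C1–C5 and C10, ring B = C5–C10, shared bond C5–C10) that carries methyls on C4 and C5, an isopropenyl group on C7, a ketone at C8 and (Z)-2-methylbut-2-enoate (angelate) esters on O3 and O9. It has six stereocentres, five of them contiguous along C3–C4–C5–C10–C9 (3R,4R,5R,10S,9R) and one at C7 (R), with quaternary C5 lying between the C4 and C10 centres. Taking the face of the C5 methyl as β, the C4 methyl, the C7 isopropenyl group, H10 and O9 are β and O3 is α. In the chair–chair conformer that holds the angular methyl axial on ring A and equatorial on ring B, every other substituent is equatorial, so the array is the thermodynamically preferred one. The fragile groups are the angelates (Z to E isomerisation to tiglates), the C8 ketone with two enolisable neighbours (C7, where the isopropenyl group can move into conjugation, and C9, where the acyloxy group can epimerise or migrate) and the acid-sensitive 1,1-disubstituted alkene. The real difficulty is twofold: a quaternary C5 flanked by two ring stereocentres, and a vicinal C8/C9 oxygen pair that must end as ketone and equatorial ester, although kinetic hydride delivery to C3 and C9 is expected from the open faces and would give axial alcohols. The key step exploits ring B, in which the C5 methyl and the C7 isopropenyl group are 1,3-related with oxygen at C9; this is the pattern of the cyclohexenone obtained by oxidising (+)-3-carene and opening its cyclopropane, whose C5=C10 bond serves as dienophile for the four carbons C1–C4 of ring A while C7 directs the diene to the opposite face.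

## Logic of the disconnections

17 ⇒ 16. The C8 carbonyl is traced back to the C8 carbinol. The ketone makes C7 and C9 epimerisable and invites conjugation of the isopropenyl group, so it is revealed last. The gain is that O8 and O9 stay chemically distinct up to the end. The forward step must be a neutral, non-enolising oxidation.

16 ⇒ 15. The O8–H bond is replaced by an O8–Si bond. The silyl ether is the label that separates O8 from O3 and O9 from the start of the route. The forward cleavage must avoid alkoxide formation, which would let the O9 acyl group move to O8.

15 ⇒ 12 + 13. The two ester C–O bonds at O3 and O9 are cut, which releases two molecules of 13 for each molecule of 12. Angelates isomerise easily, so they are attached as late as the oxygen differentiation allows, both in one operation. This leaves a diol mono-silyl ether and a commercial acid. The forward step must acylate two hindered equatorial alcohols with an α-branched Z acid, one acid molecule per hydroxyl, without Z/E isomerisation.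

12 ⇒ 11. The C3–H and C9–H carbinol bonds are removed, returning both centres to ketones. Both carbinols have the equatorial, thermodynamically favoured configuration, and the dione is what the annulation delivers. Two stereocentres are removed. The forward reduction must run under thermodynamic control, because the open faces (α at C3, β at C9) lead to axial alcohols.

11 ⇒ 6 + 8. The C4–C5 and C1–C10 bonds are cut, removing ring A as a four-carbon diene. The polarity matches (nucleophilic enol-ether terminus to the enone β-carbon), and the cut leaves a monocyclic ring B that already holds C7 and both ring B oxygens. One ring, two C–C bonds and three stereocentres (C4, C5, C10), including the quaternary one, are removed. The forward step is a cycloaddition onto a hindered β,β-disubstituted enone, face-controlled by C7, beside an acid-sensitive alkene and a silyl ether.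

6 ⇒ 5. The O–Si bond at O8 is cut. The forward silylation of an α-ketol must not enolise the enone.

5 ⇒ 3. The C8–O bond is cut (C6 of the cyclohexenone). This position is the α′-carbon of the enone and can be reached through the kinetic enolate. One stereocentre and one heteroatom are removed. The forward step needs α′ rather than γ deprotonation and oxygen transfer trans to the isopropenyl group.

3 ⇒ 2. A bond is redrawn between the carbon α to the carbonyl (C8) and the tertiary side-chain carbon (C11), re-forming the cyclopropane. This reveals the carane skeleton and so leads to the chiral pool with C7 already set. The forward opening must break the external cyclopropane bond only and lose a proton to the terminal alkene, without aromatisation.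

2 ⇒ 1. The C9 carbonyl oxygen is removed. This reaches an inexpensive enantiopure terpene whose C1 becomes C7. The forward allylic oxidation must select the ring methylene next to the unsubstituted alkene carbon.

8 ⇒ 7. The enol-ether O–Si bond is cut, giving a commercial enone. The forward enol silylation must give the Z isomer with the methyl directed outward.

## Other disconnections considered

Alternative 1: The cut is the C5–C6 bond of ring B, taken back through a [3,3] shift in which a C3–C8 bond is re-formed. The cis-decalin then becomes the bridged vinyl carbinol A1, a bicyclo[2.2.2]octenol whose alkene carries both methyls and whose carbinol carbon (future C8) sits next to a ketal carbon (future C9). In the forward direction KH with 18-crown-6 would trigger the anionic oxy-Cope rearrangement of A1: the vinyl terminus C6 bonds to the methyl-bearing alkene carbon C5, the C3–C8 bond breaks, and the C8 enolate of cis-decalin A2 results.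
- In its favour: the bicycle forces a boat-like transition state, so the cis fusion with the angular methyl is fixed by geometry. This is the equal of the chosen cycloaddition.
- In its favour: C8 appears directly as the ketone with C9 already distinguished as a ketal, and the C7–C8 enolate is formed regiospecifically for attaching the side chain.
- Better than the chosen plan on one point: the C3=C4 alkene of A2 allows a syn hydroboration, which fixes the trans relation of the C3 oxygen and the C4 methyl by mechanism rather than by an equilibrating reduction.
- Against: the usual access to bicyclo[2.2.2]octenols of this kind is an achiral cycloaddition followed by vinyl addition, so A1 would be racemic unless a resolution or an auxiliary is added; the chosen plan takes its absolute configuration from 1.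
- Against: A2 lacks C11–C13, so the isopropenyl group and the C7 configuration must still be installed next to the C8 ketone, with the isopropenyl/isopropylidene competition.
- Against: the face of the hydroboration relative to C5 is not secured (methyl on one face, ring B on the other).
- Against: the C9 ketal must later become an equatorial ester beside a C8 ketone, so the C8/C9 differentiation and the hindered C9 reduction return in reversed form.
- Comparison: structurally it builds ring B and leaves C7 bare, whereas the chosen plan builds ring A on a ring B that already carries C7. Mechanistically a sigmatropic shift replaces a Lewis-acid cycloaddition. In step economy it should be longer (side chain, hydroboration, redox adjustments, resolution).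

Alternative 2: The cut is the pair C3–C4 and C5–C10 of ring A, with ring B still open between C6 and C7. In the forward direction a chiral oxazaborolidinium Lewis acid would catalyse the endo Diels–Alder reaction of tiglic aldehyde A3 with the (1E,3E)-1-silyl diene A4, which carries the protected C9/C8 diol chain, to give the ring A cyclohexene A5.
- In its favour: the absolute configuration is set by a catalyst, and four ring stereocentres including quaternary C5 are made in one step.
- Better than the chosen plan: the cis C4/C5 methyls are encoded in the E geometry of A3, so no epimerisation is needed.
- Better than the chosen plan: the silyl group at C3 is a masked hydroxyl that can be unmasked with retention (Fleming–Tamao oxidation), so the C3 oxygen is fixed kinetically.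
- Better than the chosen plan: the C9 oxygen stereocentre is carried in from the diene and needs no reduction.
- Against: A3 is a weak α,β-disubstituted dienophile and a 1-silyl diene is only modestly activated.
- Against: A4 has two stereocentres of its own (possible mismatch with the catalyst) and needs a multistep preparation.
- Against: the allylsilane in A5 is prone to protodesilylation with allylic shift.
- Against: ring B must still be closed (C6–C7, for example by aldol chemistry after oxidation at C8), the isopropenyl group and C7 configuration added afterwards, and the C1=C2 alkene saturated before a second alkene is present.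
- Comparison: structurally it makes ring A first and postpones ring B and C7, the reverse of the chosen order. Mechanistically both are Lewis-acid [4+2] reactions; the alternative is catalytic and enantioselective, the chosen one substrate-controlled from the chiral pool. In step economy it should be clearly longer.

Alternative 3: The cut is the C9–C10 bond of ring B, a retro-ene disconnection to the α-keto aldehyde A6. This is a ring A cyclohexene with the C10=C1 alkene, the C3 silyl ether, the C4 and C5 methyls, and a C6–C7–C8(=O)–C9H=O chain on C5. In the forward direction SnCl4 (or heat) would induce the intramolecular carbonyl-ene reaction of the C9 aldehyde with the C10=C1 alkene. C9–C10 forms, the C2 hydrogen passes to oxygen, and ring B closes to the acyloin A7 with the alkene moved to C1=C2.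
- Better than the chosen plan: the C8 ketone and free C9 hydroxyl arise directly in the oxidation pattern of the target, so no C8 protecting group and no redox transposition are needed.
- Equal to the chosen plan: the tether can reach C10 only from the side of the C5–C6 bond, so the cis fusion is enforced.
- In its favour: C9 is set in a cyclic transition state rather than by a reduction.
- Against: α-keto aldehydes hydrate and oligomerise easily, and with a chelating Lewis acid the axial or equatorial placement of the C9 hydroxyl is not securely predictable.
- Against: A6 itself needs a prior enantioselective synthesis of a ring with three contiguous stereocentres including quaternary C5, with no obvious chiral-pool source.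
- Against: A7 has no isopropenyl group, and introducing it at C7 must compete with enolisation toward the more acidic C9 ketol position.
- Against: the new C1=C2 alkene, allylic to the silyl ether, must be hydrogenated.
- Comparison: structurally one C–C bond closes ring B and C7 is left empty, against two bonds closing ring A with C7 in place. Mechanistically an ene reaction sets two centres where the cycloaddition sets three. The endgame at C8/C9 would be shorter, but access to A6 and the C7 side chain should make the whole route longer.

Key step: step 6

Conventions and assumption: eremophilane numbering is used for all bicyclic compounds; β is the face of the C5 methyl. The cycloaddition is assumed to pass through the endo transition state, so 9 and 10 carry the C4 methyl trans to the C5 methyl; if the other C4 epimer forms, hydrolysis gives 11 directly.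

Step 1
Reactants: 1 (+)-3-carene [(1S,6R)-3,7,7-trimethylbicyclo[4.1.0]hept-3-ene]
Product: 2 car-3-en-5-one [(1R,6S)-4,7,7-trimethylbicyclo[4.1.0]hept-3-en-2-one]
Conditions: Cr(CO)6 (cat.), t-BuOOH, MeCN, reflux
Reagents that add atoms: tert-butyl hydroperoxide, CC(C)(C)OO
Why: Chromium-catalysed allylic C–H oxidation should go at the ring methylene next to the unsubstituted alkene carbon and give the β-methyl enone; the two ring-fusion stereocentres are not touched.

Step 2
Reactants: 2 car-3-en-5-one
Product: 3 (5S)-3-methyl-5-(prop-1-en-2-yl)cyclohex-2-en-1-one
Conditions: TsOH·H2O (cat.), toluene, 80 °C, stopped at full conversion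
Reagents that add atoms: none
Why: Acid-catalysed homo-conjugate opening of the cyclopropyl ketone: the external ring bond that overlaps with the protonated enone should break to the tertiary cation, which loses a methyl proton (E1) to give the isopropenyl group. The carbon that becomes C7 is not involved and keeps its configuration.

Step 3
Reactants: 3 (5S)-3-methyl-5-(prop-1-en-2-yl)cyclohex-2-en-1-one
Product: 5 (5R,6R)-6-hydroxy-3-methyl-5-(prop-1-en-2-yl)cyclohex-2-en-1-one, via lithium dienolate 4 (not isolated)
Conditions: LiN(iPr)2, THF, −78 °C; then 2-(phenylsulfonyl)-3-phenyloxaziridine, −78 °C; aq. NH4Cl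
Reagents that add atoms: 2-(phenylsulfonyl)-3-phenyloxaziridine, O=S(=O)(N1OC1c1ccccc1)c1ccccc1
Why: Kinetic α′-deprotonation gives the cross-conjugated enolate, and N-sulfonyloxaziridine hydroxylation of the enolate should deliver oxygen anti to the neighbouring isopropenyl group, giving the trans ketol (also the more stable epimer).

Step 4
Reactants: 5 (5R,6R)-6-hydroxy-3-methyl-5-(prop-1-en-2-yl)cyclohex-2-en-1-one
Product: 6 (5R,6R)-6-(tert-butyldimethylsilyloxy)-3-methyl-5-(prop-1-en-2-yl)cyclohex-2-en-1-one
Conditions: TBSCl, imidazole, DMF, rt
Reagents that add atoms: tert-butyldimethylsilyl chloride, CC(C)(C)[Si](C)(C)Cl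
Why: Standard silylation of a secondary alcohol under weakly basic conditions that do not enolise the enone; the silyl ether marks O8 and is bulky and poorly Lewis-basic, which suits the coming Lewis-acid step.

Step 5
Reactants: 7 ethyl vinyl ketone (pent-1-en-3-one)
Product: 8 (Z)-3-(tert-butyldimethylsilyloxy)penta-1,3-diene
Conditions: TBSOTf, Et3N, Et2O, 0 °C to rt
Reagents that add atoms: tert-butyldimethylsilyl trifluoromethanesulfonate, CC(C)(C)[Si](C)(C)OS(=O)(=O)C(F)(F)F
Why: Soft enolisation with O-silylation of the ethyl ketone; the Z enol ether (methyl cis to oxygen, outward on the s-cis diene) is expected because it avoids allylic strain between the methyl and the vinyl group.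

Step 6
Reactants: 6 (5R,6R)-6-(tert-butyldimethylsilyloxy)-3-methyl-5-(prop-1-en-2-yl)cyclohex-2-en-1-one; 8 (Z)-3-(tert-butyldimethylsilyloxy)penta-1,3-diene
Product: 11 8α-(tert-butyldimethylsilyloxy)-10βH-eremophil-11-ene-3,9-dione (cis-fused; 4β,5β-dimethyl; 7β-isopropenyl), via silyl enol ether cycloadduct 9 (not isolated), via 4-epi-dione 10 (not isolated)
Conditions: AlBr3/AlMe3 (5:1), toluene/CH2Cl2, −20 to 0 °C; then 1 M HCl, THF, rt
Reagents that add atoms: none
Why: The mixed aluminium Lewis acid binds the C9 carbonyl of 6 and lowers the LUMO of the hindered β,β-disubstituted enone so that the electron-rich 2-silyloxydiene 8 can add in a normal-demand Diels–Alder reaction; the closest known reaction type is the AlBr3/AlMe3-promoted cycloaddition of 2-silyloxydienes with β-methylcyclohexenones that gives cis-decalins with an angular methyl. Enol-ether polarity sets the regiochemistry: the nucleophilic methyl-bearing terminus (C4) bonds to the enone β-carbon (C5) and the vinyl terminus (C1) to the α-carbon (C10). Ring A closes as the six-membered ring of an intermolecular [4+2] cycloaddition, suprafacial on both partners; in the stepwise limit it is a Mukaiyama–Michael addition followed by a 6-endo-trig Michael closure of the aluminium enolate onto the silyloxocarbenium-activated vinyl group, with the same result. C5 is controlled by the C7 stereocentre: the diene should attack the half-chair enone axially on the face anti to the pseudo-equatorial isopropenyl group (the pseudo-equatorial C8 silyloxy group lies near the enone plane and does not shield that face), which leaves the angular methyl cis to the isopropenyl group. C10 is controlled by the topology of the addition, since C1 is delivered to the same face as C4, so the fusion is cis with H10 on the side of the C5 methyl. C4 is set kinetically by the Z diene geometry and the endo transition state (methyl trans to the C5 methyl in 9) and is then corrected under thermodynamic control: after hydrolysis of the enol ether, acid-catalysed enolisation of the C3 ketone of 10 should move the methyl to the equatorial position cis to the angular methyl, because the other epimer is axial and syn-axial to C9 in the chair–chair conformer that keeps the angular methyl axial on ring A. The step needs chemoselectivity for the enone over the isopropenyl group and survival of the C8 silyl ether: AlMe3 scavenges protic acid that would start cationic reactions of the alkene, the low temperature and the bulky, poorly basic silyl ether oxygen disfavour ionisation at C8, and the dilute acid of the work-up should cleave only the silyl enol ether.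

Step 7
Reactants: 11 8α-(tert-butyldimethylsilyloxy)-10βH-eremophil-11-ene-3,9-dione
Product: 12 8α-(tert-butyldimethylsilyloxy)-10βH-eremophil-11-ene-3α,9β-diol
Conditions: Al(OiPr)3, iPrOH/toluene, reflux with slow removal of acetone, then continued heating with a trace of acetone; aq. KNaC4H4O6
Reagents that add atoms: none
Why: Meerwein–Ponndorf–Verley reduction is a reversible hydride transfer, so with a little acetone present the aluminium alkoxides should equilibrate to the thermodynamic diol. C3 (α-OH) and C9 (β-OH) are then set equatorial, because the axial epimers are syn-axial to the C5 methyl and to C4 respectively, whereas irreversible hydride attack from the open faces would give those axial epimers. The cis fusion (a trans fusion would force the C7 isopropenyl group syn-axial to the angular methyl), C4 and C8 are already in their most stable configurations, so enolisation under these conditions is harmless and any residual C4 epimer converges.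

Step 8
Reactants: 12 8α-(tert-butyldimethylsilyloxy)-10βH-eremophil-11-ene-3α,9β-diol; 13 angelic acid [(Z)-2-methylbut-2-enoic acid] (one molecule per hydroxyl; the second molecule is entered under the reagents)
Product: 15 3α,9β-bis(angeloyloxy)-8α-(tert-butyldimethylsilyloxy)-10βH-eremophil-11-ene, via angelic 2,4,6-trichlorobenzoic anhydride 14 (not isolated)
Conditions: 13 (3 equiv), 2,4,6-Cl3C6H2COCl (3 equiv), Et3N, toluene, rt; then 12, 80 °C
Reagents that add atoms: angelic acid (second molar equivalent of 13, for the second ester), C/C=C(/C)C(=O)O
Why: Yamaguchi-type esterification through the mixed anhydride, in which each alcohol attacks the unshielded angeloyl carbonyl, so two molecules of 13 are consumed, one for O3 and one for the more hindered O9. No nucleophilic acyl-transfer catalyst is used, which avoids the addition–elimination path that turns angelates into tiglates; no stereocentre is affected.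

Step 9
Reactants: 15 3α,9β-bis(angeloyloxy)-8α-(tert-butyldimethylsilyloxy)-10βH-eremophil-11-ene
Product: 16 3α,9β-bis(angeloyloxy)-10βH-eremophil-11-en-8α-ol
Conditions: HF·pyridine, pyridine, THF, 0 °C to rt
Reagents that add atoms: none
Why: Fluoride cleavage of the Si–O bond under buffered, weakly acidic conditions generates no alkoxide, so the O9 angeloyl group should not migrate to the freed O8 and both esters should survive.

Step 10
Reactants: 16 3α,9β-bis(angeloyloxy)-10βH-eremophil-11-en-8α-ol
Product: 17 3α,9β-bis(angeloyloxy)-10βH-eremophil-11-en-8-one [(3R,4R,5R,7R,9R,10S), CNP0174755.1]
Conditions: Dess–Martin periodinane, pyridine, CH2Cl2, 0 °C to rt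
Reagents that add atoms: none
Why: Dess–Martin oxidation of the secondary carbinol under buffered, non-basic conditions. C7 and C9 become α to the ketone only here; both are already equatorial and see no base, so epimerisation and conjugation of the isopropenyl group should not occur.

Compound list
1 | (+)-3-carene, (1S,6R)-3,7,7-trimethylbicyclo[4.1.0]hept-3-ene | CC1=CC[C@@H]2[C@H](C1)C2(C)C | starting material
2 | car-3-en-5-one, (1R,6S)-4,7,7-trimethylbicyclo[4.1.0]hept-3-en-2-one | CC1=CC(=O)[C@@H]2[C@H](C1)C2(C)C | intermediate
3 | (5S)-3-methyl-5-(prop-1-en-2-yl)cyclohex-2-en-1-one | CC1=CC(=O)C[C@H](C1)C(C)=C | intermediate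
4 | lithium cross-conjugated dienolate of 3 (O–C1=C6, C2=C3) | CC1=CC(O[Li])=C[C@H](C1)C(C)=C | intermediate
5 | (5R,6R)-6-hydroxy-3-methyl-5-(prop-1-en-2-yl)cyclohex-2-en-1-one (trans) | CC1=CC(=O)[C@H](O)[C@H](C1)C(C)=C | intermediate
6 | (5R,6R)-6-(tert-butyldimethylsilyloxy)-3-methyl-5-(prop-1-en-2-yl)cyclohex-2-en-1-one (trans) | CC1=CC(=O)[C@H](O[Si](C)(C)C(C)(C)C)[C@H](C1)C(C)=C | intermediate
7 | ethyl vinyl ketone (pent-1-en-3-one) | CCC(=O)C=C | starting material
8 | (Z)-3-(tert-butyldimethylsilyloxy)penta-1,3-diene | C=C/C(O[Si](C)(C)C(C)(C)C)=C/C | intermediate
9 | 3,8α-bis(tert-butyldimethylsilyloxy)-4α-methyl-10βH-eremophila-2,11-dien-9-one (endo cycloadduct, 4-epi) | C=C(C)[C@H]1C[C@@]2(C)[C@H](CC=C(O[Si](C)(C)C(C)(C)C)[C@H]2C)C(=O)[C@@H]1O[Si](C)(C)C(C)(C)C | intermediate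
10 | 8α-(tert-butyldimethylsilyloxy)-4-epi-10βH-eremophil-11-ene-3,9-dione (4α-methyl) | C=C(C)[C@H]1C[C@@]2(C)[C@H](CCC(=O)[C@H]2C)C(=O)[C@@H]1O[Si](C)(C)C(C)(C)C | intermediate
11 | 8α-(tert-butyldimethylsilyloxy)-10βH-eremophil-11-ene-3,9-dione (cis-fused; 4β,5β-dimethyl; 7β-isopropenyl) | C=C(C)[C@H]1C[C@@]2(C)[C@H](CCC(=O)[C@@H]2C)C(=O)[C@@H]1O[Si](C)(C)C(C)(C)C | intermediate
12 | 8α-(tert-butyldimethylsilyloxy)-10βH-eremophil-11-ene-3α,9β-diol | C=C(C)[C@H]1C[C@@]2(C)[C@H](CC[C@@H](O)[C@@H]2C)[C@@H](O)[C@@H]1O[Si](C)(C)C(C)(C)C | intermediate
13 | angelic acid, (Z)-2-methylbut-2-enoic acid | C/C=C(/C)C(=O)O | starting material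
14 | angelic 2,4,6-trichlorobenzoic anhydride | C/C=C(/C)C(=O)OC(=O)c1c(Cl)cc(Cl)cc1Cl | intermediate
15 | 3α,9β-bis(angeloyloxy)-8α-(tert-butyldimethylsilyloxy)-10βH-eremophil-11-ene | C=C(C)[C@H]1C[C@@]2(C)[C@H](CC[C@@H](OC(=O)/C(C)=C\C)[C@@H]2C)[C@@H](OC(=O)/C(C)=C\C)[C@@H]1O[Si](C)(C)C(C)(C)C | intermediate
16 | 3α,9β-bis(angeloyloxy)-10βH-eremophil-11-en-8α-ol | C=C(C)[C@H]1C[C@@]2(C)[C@H](CC[C@@H](OC(=O)/C(C)=C\C)[C@@H]2C)[C@@H](OC(=O)/C(C)=C\C)[C@@H]1O | intermediate
17 | 3α,9β-bis(angeloyloxy)-10βH-eremophil-11-en-8-one, (3R,4R,5R,7R,9R,10S) | C=C(C)[C@H]1C[C@@]2(C)[C@H](CC[C@@H](OC(=O)/C(C)=C\C)[C@@H]2C)[C@@H](OC(=O)/C(C)=C\C)C1=O | target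

Total step count: 10. Longest linear sequence: 9 steps (steps 1–4 and 6–10 from 1); step 5 is a one-step branch.

Least certain steps

Step 6 (key step). The most likely failure is that the cycloaddition on the oxygen-substituted, hindered enone is slow enough for Lewis-acid side processes to take over: loss of the α′-silyloxy group, protodesilylation of the diene, or cationic reactions of the isopropenyl group. Facial selectivity would also erode if the enone reacted through its diaxial conformer.
Fallback: move the C8 oxygenation behind the annulation. Starting from 3 and 8, the same AlBr3/AlMe3 promoter acts on the enone without the α′-substituent, which is the substrate type of the closest precedent. With an amine-buffered work-up this should give the 8-deoxy silyl enol ether cycloadduct F1. In F1 the C3 carbonyl is masked, so LiN(iPr)2 can enolise only the C9 ketone, kinetically toward the C8 methylene, and oxaziridine hydroxylation then gives the 8-hydroxy ketone F2 (drawn as the 8α epimer). TBSCl/imidazole converts F2 into 9. The acid treatment of step 6 then hydrolyses the enol ether and equilibrates C4, and if necessary the epimerisable C8, returning to the route at 11.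

Step 7. The risks are incomplete equilibration, because the hindered aluminium alkoxides of the kinetic axial alcohols may re-oxidise only slowly, and O8 to O9 silyl migration in the alkoxide at reflux.
Fallback: separate reduction from stereocontrol. From 11, NaBH4 with CeCl3·7H2O in MeOH at −20 °C should reduce both ketones quickly and without alkoxide build-up, giving the kinetic diol F3 (drawn as the 3β,9α diaxial diol; mixtures are acceptable). The free carbinol centres are then epimerised by reversible hydrogen transfer with catalytic (η5-C5Ph5)Ru(CO)2Cl and catalytic KOtBu in toluene at rt to 60 °C. This should converge on the all-equatorial diol, returning at 12.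

Step 2. The risk is over-isomerisation: re-protonation of the isopropenyl group, drift to the isopropylidene isomer and onward to the conjugated dienone and the aromatic phenol, or competing cleavage of the ring-fusion cyclopropane bond.
Fallback: open the ring with a nucleophile while the carbonyl is masked. From 2, Me3SiI (from Me3SiCl and NaI, MeCN, −20 °C) should give the tertiary iodide as its silyl dienol ether F4. DBU then eliminates HI toward the methyl groups; because the ketone is held as the enol ether, re-closure to the cyclopropane cannot occur, and the product is the isopropenyl silyl dienol ether F5. Brief treatment of F5 with dilute aqueous acid returns to the route at 3.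

Step 8. The risks are Z to E isomerisation of the angeloyl groups during the prolonged heating needed for the hindered O9, and incomplete acylation next to the silyl ether, which would stop at the O3 mono-ester.
Fallback: build the Z alkene on the molecule instead of transferring it. From 12, carbodiimide coupling with 2-[bis(2,2,2-trifluoroethoxy)phosphoryl]propanoic acid gives the bis(phosphonopropionate) F6. A double Still–Gennari olefination of F6 with acetaldehyde (KN(SiMe3)2, 18-crown-6, THF, −78 °C) should form both (Z)-2-methylbut-2-enoates, returning at 15.

Further compounds
F1 | step 6 | 3-(tert-butyldimethylsilyloxy)-4α-methyl-10βH-eremophila-2,11-dien-9-one (cycloadduct of 3 and 8, no C8 oxygen) | C=C(C)[C@H]1C[C@@]2(C)[C@H](CC=C(O[Si](C)(C)C(C)(C)C)[C@H]2C)C(=O)C1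
F2 | step 6 | 8α-hydroxy-3-(tert-butyldimethylsilyloxy)-4α-methyl-10βH-eremophila-2,11-dien-9-one | C=C(C)[C@H]1C[C@@]2(C)[C@H](CC=C(O[Si](C)(C)C(C)(C)C)[C@H]2C)C(=O)[C@@H]1O
F3 | step 7 | 8α-(tert-butyldimethylsilyloxy)-10βH-eremophil-11-ene-3β,9α-diol (kinetic diaxial diol) | C=C(C)[C@H]1C[C@@]2(C)[C@H](CC[C@H](O)[C@@H]2C)[C@H](O)[C@@H]1O[Si](C)(C)C(C)(C)C
F4 | step 2 | trimethylsilyl dienol ether of 5-(2-iodopropan-2-yl)-3-methylcyclohex-2-enone (O–C1=C6, C2=C3; C5 as in 3) | CC1=CC(O[Si](C)(C)C)=C[C@H](C1)C(C)(C)I
F5 | step 2 | trimethylsilyl dienol ether of 3 (O–C1=C6, C2=C3) | CC1=CC(O[Si](C)(C)C)=C[C@H](C1)C(C)=C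
F6 | step 8 | 3α,9β-bis{2-[bis(2,2,2-trifluoroethoxy)phosphoryl]propanoyloxy}-8α-(tert-butyldimethylsilyloxy)-10βH-eremophil-11-ene (phosphonate α-carbons as epimer mixtures) | C=C(C)[C@H]1C[C@@]2(C)[C@H](CC[C@@H](OC(=O)C(C)P(=O)(OCC(F)(F)F)OCC(F)(F)F)[C@@H]2C)[C@@H](OC(=O)C(C)P(=O)(OCC(F)(F)F)OCC(F)(F)F)[C@@H]1O[Si](C)(C)C(C)(C)C
A1 | alternative 1 | 3,3-dimethoxy-5,6-dimethyl-2-vinylbicyclo[2.2.2]oct-5-en-2-ol (vinyl syn to the ring alkene) | C=C[C@]1(O)C(OC)(OC)[C@H]2CC[C@@H]1C(C)=C2C
A2 | alternative 1 | 9,9-dimethoxy-11,12,13-trinor-cis-eremophil-3-en-8-one | O=C1CC[C@@]2(C)[C@H](CCC=C2C)C1(OC)OC
A3 | alternative 2 | tiglic aldehyde, (E)-2-methylbut-2-enal | C/C=C(\C)C=O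
A4 | alternative 2 | (1E,3E)-1-(dimethylphenylsilyl)-5-(4-methoxybenzyloxy)-6-(tert-butyldimethylsilyloxy)hepta-1,3-diene (C9 and C8 configured as in A5) | C[C@H](O[Si](C)(C)C(C)(C)C)[C@H](OCc1ccc(OC)cc1)/C=C/C=C/[Si](C)(C)c1ccccc1
A5 | alternative 2 | ring A cyclohexene adduct: C6 formyl and methyl on C5, methyl on C4, dimethylphenylsilyl on C3, protected C9/C8 chain on C10 | O=C[C@@]1(C)[C@H](C=C[C@@H]([Si](C)(C)c2ccccc2)[C@@H]1C)[C@@H](OCc3ccc(OC)cc3)[C@@H](O[Si](C)(C)C(C)(C)C)C
A6 | alternative 3 | 4-[(1S,5R,6R)-5-(tert-butyldimethylsilyloxy)-1,6-dimethylcyclohex-2-en-1-yl]-2-oxobutanal (3α-silyloxy, 4β,5β-dimethyl, C10=C1 alkene in eremophilane terms) | O=CC(=O)CC[C@@]1(C)C=CC[C@@H](O[Si](C)(C)C(C)(C)C)[C@@H]1C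
A7 | alternative 3 | 3-(tert-butyldimethylsilyloxy)-9-hydroxy-11,12,13-trinor-cis-eremophil-1-en-8-one | O=C1CC[C@@]2(C)[C@H](C=C[C@@H](O[Si](C)(C)C(C)(C)C)[C@@H]2C)[C@H]1O
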